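## Retrosynthetic overview

1. Numbering: ring C1 (C(Cl)CH3), C2 (CH2), C3 (quaternary, bearing CH3 and the bromovinyl group C7=C8), C4 (CHBr), C5 (CH2), C6 (CHCl). The strategy rests on C3. Its in-ring branch C4 and its exocyclic branch C7 can both be formyl groups of a prochiral malonaldehyde, and C4/C6 stand in the 1,3-dioxygen relationship of an aldol.
2. Endgame: the cis C1,C6-dichloride comes from the alpha C1–C6 epoxide by double inversion. The beta C4 bromide comes from the alpha C4 alcohol by inversion. The E-bromovinyl group comes from the C7 aldehyde by Takai olefination.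
3. The epoxide comes from the C1=C6 alkene under direction by C4–OH. The alkene comes from the C6 ketone through its more substituted enol triflate.
4. The only ring, the cyclohexane, is closed by an amine-catalysed desymmetrising aldol (C4–C5 bond) of an open-chain keto dialdehyde. This sets C3 and C4 in one event.
5. The keto dialdehyde is made in three steps from diethyl methylmalonate and 3-methylbut-3-en-2-one (Michael addition, LiAlH4, Swern).

Key step: step 4

Convention: the numbering C1–C8 above is kept for every compound. Beta is the ring face that carries C7 on C3, and alpha is the face of the C3 methyl group.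

Assumption: the sense of induction is carried over from the proline-catalysed closure of 2-methyl-2-(3-oxobutyl)-1,3-diketones, where (S)-proline gives the mirror-image arrangement at the quaternary carbon. (R)-Proline is therefore used; should the sense prove opposite, (S)-proline is taken and nothing else changes.

## Route

Step 1
Reactants: 1 diethyl 2-methylpropanedioate; 2 3-methylbut-3-en-2-one
Product: 3 diethyl 2-methyl-2-(2-methyl-3-oxobutyl)propanedioate (racemic)
Conditions: NaOEt (0.1 equiv), EtOH, 0 °C to rt
Reagents that add atoms: none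
Why: Base-catalysed Michael addition in which the malonate anion adds to the unsubstituted methylene terminus of enone 2 and builds the quaternary carbon C3, while the catalytic amount of alkoxide and the low temperature keep the adduct from a Claisen-type ring closure; the new C1 centre is formed racemic.

Step 2
Reactants: 3 diethyl 2-methyl-2-(2-methyl-3-oxobutyl)propanedioate
Product: 4 2-(hydroxymethyl)-2,4-dimethylhexane-1,5-diol (diastereomer mixture)
Conditions: LiAlH4, THF, 0 °C to reflux; aq. NaOH work-up
Reagents that add atoms: none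
Why: LiAlH4 reduces both esters and the ketone in one operation, a standard reduction of 2,2-disubstituted malonates to 1,3-diols, and the mixture of carbinol epimers is of no consequence because that carbon returns to the ketone level in step 3.

Step 3
Reactants: 4 2-(hydroxymethyl)-2,4-dimethylhexane-1,5-diol
Product: 5 2-methyl-2-(2-methyl-3-oxobutyl)propanedial (racemic at C1)
Conditions: (COCl)2, DMSO, CH2Cl2, −78 °C; then Et3N, −78 to 0 °C
Reagents that add atoms: none
Why: In the Swern oxidation all three hydroxyl groups are activated at −78 °C before any carbonyl group exists, so no lactol can form, and the resulting malonaldehyde has no alpha hydrogen and cannot enolise; 5 is kept cold, passed through a short silica pad and used at once because nucleophiles can deformylate it.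

Step 4
Reactants: 5 2-methyl-2-(2-methyl-3-oxobutyl)propanedial
Product: 7 (1R,2R,5RS)-2-hydroxy-1,5-dimethyl-4-oxocyclohexane-1-carbaldehyde, via proline enamine 6 (not isolated)
Conditions: (R)-proline (20 mol %), DMF, 0 °C to rt
Reagents that add atoms: none
Why: (R)-Proline condenses with the methyl ketone to give the less substituted enamine 6 (C5=C6), whose carboxylic acid hydrogen-bonds to one formyl oxygen while C5 attacks that carbonyl carbon (C4) through a chair-like transition state, and hydrolysis of the resulting iminium ion releases ketol 7 and the catalyst. The closest known reaction type is the Hajos-Parrish-Eder-Sauer-Wiechert aldolisation of 2-methyl-2-(3-oxobutyl)-1,3-diketones, of which 5 is the open-chain dialdehyde analogue. Both enamine carbons C5 and C6 end up inside the new ring, so the cyclohexanone is closed in the favoured 6-(enolendo)-exo-trig mode; the alternative enamine at C1 could only close a four-membered ring and the formyl groups have no alpha hydrogen, so only one ring-forming pathway is open. C3 is set by which enantiotopic formyl group the acid function of the catalyst can reach, which is why the catalyst enantiomer decides the absolute configuration. C4 is set by the carbonyl face: the hydrogen bond requires the developing alkoxide to be axial (gauche to C6), and the chair that then places the C3 methyl equatorial and the smaller spectator formyl axial, with its dipole opposed to the reacting carbonyl, gives hydroxyl (alpha) trans to formyl (beta). The step needs enantiotopic-group selectivity, face selectivity and a stop at the ketol stage before dehydration; the racemic C1 centre makes 7 a pair of C1 epimers that converge in step 8.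

Step 5
Reactants: 7 (1R,2R,5RS)-2-hydroxy-1,5-dimethyl-4-oxocyclohexane-1-carbaldehyde
Product: 8 (1R,2R,5RS)-2-[(tert-butyldimethylsilyl)oxy]-1,5-dimethyl-4-oxocyclohexane-1-carbaldehyde
Conditions: TBSOTf, 2,6-lutidine, CH2Cl2, −78 to 0 °C
Reagents that add atoms: tert-butyldimethylsilyl trifluoromethanesulfonate, CC(C)(C)[Si](C)(C)OS(=O)(=O)C(F)(F)F
Why: A silyl triflate with a hindered pyridine base silylates the neopentyl-type secondary alcohol at low temperature without the basic conditions that would trigger retro-aldol cleavage or E1cB loss of the beta oxygen.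

Step 6
Reactants: 8 (1R,2R,5RS)-2-[(tert-butyldimethylsilyl)oxy]-1,5-dimethyl-4-oxocyclohexane-1-carbaldehyde
Product: 9 (2RS,4S,5R)-5-[(tert-butyldimethylsilyl)oxy]-4-(hydroxymethyl)-2,4-dimethylcyclohexan-1-one
Conditions: NaBH(OAc)3, toluene, 70 °C
Reagents that add atoms: none
Why: Chemoselective triacetoxyborohydride reduction, in which this weak hydride donor reduces aldehydes but leaves ketones untouched unless a free neighbouring hydroxyl delivers it, so with C4–OH already silylated only the formyl group C7 is reduced.

Step 7
Reactants: 9 (2RS,4S,5R)-5-[(tert-butyldimethylsilyl)oxy]-4-(hydroxymethyl)-2,4-dimethylcyclohexan-1-one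
Product: 10 (2RS,4S,5R)-5-[(tert-butyldimethylsilyl)oxy]-4-{[(tert-butyldimethylsilyl)oxy]methyl}-2,4-dimethylcyclohexan-1-one
Conditions: TBSCl, imidazole, DMF, rt
Reagents that add atoms: tert-butyldimethylsilyl chloride, CC(C)(C)[Si](C)(C)Cl
Why: Standard silylation of a primary alcohol, which masks C7 as a silyl ether that is inert to Tf2O, palladium and formate, whereas an acetal of the aldehyde would be at risk from the strongly electrophilic reagent of step 8.

Step 8
Reactants: 10 (2RS,4S,5R)-5-[(tert-butyldimethylsilyl)oxy]-4-{[(tert-butyldimethylsilyl)oxy]methyl}-2,4-dimethylcyclohexan-1-one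
Product: 11 (4S,5R)-5-[(tert-butyldimethylsilyl)oxy]-4-{[(tert-butyldimethylsilyl)oxy]methyl}-2,4-dimethylcyclohex-1-en-1-yl trifluoromethanesulfonate
Conditions: Tf2O, 2,6-di-tert-butyl-4-methylpyridine, CH2Cl2, 0 °C to rt
Reagents that add atoms: trifluoromethanesulfonic anhydride, O=S(=O)(OS(=O)(=O)C(F)(F)F)C(F)(F)F
Why: Enol triflate formation under non-enolate conditions passes through the O-triflyl oxocarbenium ion, which loses the proton that gives the more substituted alkene (C1–H rather than C5–H, the latter also being deactivated by the adjacent C4–O bond), so both C1 epimers should converge on the tetrasubstituted C1=C6 triflate without an enolate that could expel the silyloxy group, and any C5=C6 regioisomer is removed by chromatography.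

Step 9
Reactants: 11 (4S,5R)-5-[(tert-butyldimethylsilyl)oxy]-4-{[(tert-butyldimethylsilyl)oxy]methyl}-2,4-dimethylcyclohex-1-en-1-yl trifluoromethanesulfonate
Product: 12 bis(tert-butyldimethylsilyl) ether of (1R,6S)-6-(hydroxymethyl)-4,6-dimethylcyclohex-3-en-1-ol
Conditions: Pd(OAc)2 (5 mol %), PPh3 (10 mol %), HCO2H, n-Bu3N, DMF, 60 °C
Reagents that add atoms: none
Why: Palladium-catalysed formate reduction of an enol triflate, in which oxidative addition of zerovalent palladium into the C6–O bond, formate exchange, loss of CO2 and reductive elimination replace OTf by H with the double bond held at C1=C6.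

Step 10
Reactants: 12 bis(tert-butyldimethylsilyl) ether of (1R,6S)-6-(hydroxymethyl)-4,6-dimethylcyclohex-3-en-1-ol
Product: 13 (1R,6S)-6-(hydroxymethyl)-4,6-dimethylcyclohex-3-en-1-ol
Conditions: n-Bu4NF, THF, rt to 45 °C
Reagents that add atoms: none
Why: Fluoride cleaves both silyl ethers in one operation, and the diol carries no group that is sensitive to the basic medium.

Step 11
Reactants: 13 (1R,6S)-6-(hydroxymethyl)-4,6-dimethylcyclohex-3-en-1-ol
Product: 14 (1R,6R)-6-hydroxy-1,3-dimethylcyclohex-3-ene-1-carbaldehyde
Conditions: TEMPO (10 mol %), PhI(OAc)2, CH2Cl2, rt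
Reagents that add atoms: none
Why: The oxoammonium salt formed from TEMPO oxidises the primary alcohol much faster than the hindered secondary one and stops at the aldehyde in the absence of water, and removing the beta-face C7 hydroxyl here also takes away a group that could misdirect the epoxidation of step 13.

Step 12
Reactants: 14 (1R,6R)-6-hydroxy-1,3-dimethylcyclohex-3-ene-1-carbaldehyde
Product: 15 (1R,6S)-6-[(E)-2-bromoethenyl]-4,6-dimethylcyclohex-3-en-1-ol
Conditions: CrBr3, LiAlH4, THF, 0 °C to rt; then CHBr3 and 14, THF, 0 to 50 °C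
Reagents that add atoms: bromoform, BrC(Br)Br
Why: Takai olefination, in which the geminal dichromium species from CHBr3 and divalent chromium adds to the aldehyde and eliminates to the E-alkene, favoured further by the bulky quaternary C3; the bromide salt instead of CrCl2 avoids halogen exchange to a vinyl chloride, the free hydroxyl is tolerated, and the step is placed before any epoxide or alkyl halide that divalent chromium might reduce is present.

Step 13
Reactants: 15 (1R,6S)-6-[(E)-2-bromoethenyl]-4,6-dimethylcyclohex-3-en-1-ol
Product: 16 (1S,3R,4S,6R)-4-[(E)-2-bromoethenyl]-4,6-dimethyl-7-oxabicyclo[4.1.0]heptan-3-ol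
Conditions: VO(acac)2 (5 mol %), t-BuOOH (in decane), CH2Cl2, 0 °C to rt
Reagents that add atoms: tert-butyl hydroperoxide, CC(C)(C)OO
Why: Vanadium-catalysed hydroxyl-directed epoxidation of a homoallylic cyclohexenol, in which the axial C4 alkoxide binds the vanadium peroxide and delivers oxygen to its own alpha face, setting C1 and C6, while the electron-poor bromoalkene on the opposite face is not attacked.

Step 14
Reactants: 16 (1S,3R,4S,6R)-4-[(E)-2-bromoethenyl]-4,6-dimethyl-7-oxabicyclo[4.1.0]heptan-3-ol
Product: 18 (1R,3S,4S,6S)-4-bromo-3-[(E)-2-bromoethenyl]-1,3-dimethyl-7-oxabicyclo[4.1.0]heptane, via alkoxyphosphonium bromide 17 (not isolated)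
Conditions: CBr4, P(n-C8H17)3, toluene, 70 °C
Reagents that add atoms: carbon tetrabromide, BrC(Br)(Br)Br
Why: Appel-type bromination in which bromide displaces the axial alpha oxyphosphonium group of 17 by SN2 with inversion to give the equatorial beta bromide; it is placed after the epoxidation because the C1=C6 alkene of 15 is homoallylic to C4 and could participate with retention, whereas the epoxide oxygen lies on the face of the leaving group and cannot participate, and the neutral medium is of the kind routinely used on epoxy alcohols.

Step 15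
Reactants: 18 (1R,3S,4S,6S)-4-bromo-3-[(E)-2-bromoethenyl]-1,3-dimethyl-7-oxabicyclo[4.1.0]heptane
Product: 20 (1S,2S,4R,5S)-2-bromo-1-[(E)-2-bromoethenyl]-4,5-dichloro-1,5-dimethylcyclohexane, via chloro alkoxyphosphonium chloride 19 (not isolated)
Conditions: PPh3, N-chlorosuccinimide, toluene, 90 °C
Reagents that add atoms: N-chlorosuccinimide, O=C1CCC(=O)N1Cl
Why: Deoxydichlorination of an epoxide by a chlorophosphonium salt, in which the phosphorus binds the epoxide oxygen, chloride opens the activated ring at the tertiary C1 from the beta face in the trans-diaxial sense (inversion) to give 19, and a second chloride displaces Ph3PO from the secondary C6 with inversion, so that both chlorines end up beta (cis) and the C1 methyl alpha.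

## Compound list

1 | diethyl 2-methylpropanedioate (diethyl methylmalonate) | CCOC(=O)C(C)C(=O)OCC | starting material
2 | 3-methylbut-3-en-2-one | CC(=C)C(C)=O | starting material
3 | diethyl 2-methyl-2-(2-methyl-3-oxobutyl)propanedioate | CCOC(=O)C(C)(CC(C)C(C)=O)C(=O)OCC | intermediate
4 | 2-(hydroxymethyl)-2,4-dimethylhexane-1,5-diol | CC(O)C(C)CC(C)(CO)CO | intermediate
5 | 2-methyl-2-(2-methyl-3-oxobutyl)propanedial | CC(=O)C(C)CC(C)(C=O)C=O | intermediate
6 | (2R)-1-(5-formyl-3,5-dimethyl-6-oxohex-1-en-2-yl)pyrrolidine-2-carboxylic acid | C=C(N1CCC[C@@H]1C(=O)O)C(C)CC(C)(C=O)C=O | intermediate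
7 | (1R,2R,5RS)-2-hydroxy-1,5-dimethyl-4-oxocyclohexane-1-carbaldehyde | CC1C[C@@](C)(C=O)[C@H](O)CC1=O | intermediate
8 | (1R,2R,5RS)-2-[(tert-butyldimethylsilyl)oxy]-1,5-dimethyl-4-oxocyclohexane-1-carbaldehyde | CC1C[C@@](C)(C=O)[C@H](O[Si](C)(C)C(C)(C)C)CC1=O | intermediate
9 | (2RS,4S,5R)-5-[(tert-butyldimethylsilyl)oxy]-4-(hydroxymethyl)-2,4-dimethylcyclohexan-1-one | CC1C[C@@](C)(CO)[C@H](O[Si](C)(C)C(C)(C)C)CC1=O | intermediate
10 | (2RS,4S,5R)-5-[(tert-butyldimethylsilyl)oxy]-4-{[(tert-butyldimethylsilyl)oxy]methyl}-2,4-dimethylcyclohexan-1-one | CC1C[C@@](C)(CO[Si](C)(C)C(C)(C)C)[C@H](O[Si](C)(C)C(C)(C)C)CC1=O | intermediate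
11 | (4S,5R)-5-[(tert-butyldimethylsilyl)oxy]-4-{[(tert-butyldimethylsilyl)oxy]methyl}-2,4-dimethylcyclohex-1-en-1-yl trifluoromethanesulfonate | CC=1C[C@@](C)(CO[Si](C)(C)C(C)(C)C)[C@H](O[Si](C)(C)C(C)(C)C)CC=1OS(=O)(=O)C(F)(F)F | intermediate
12 | bis(tert-butyldimethylsilyl) ether of (1R,6S)-6-(hydroxymethyl)-4,6-dimethylcyclohex-3-en-1-ol | CC=1C[C@@](C)(CO[Si](C)(C)C(C)(C)C)[C@H](O[Si](C)(C)C(C)(C)C)CC=1 | intermediate
13 | (1R,6S)-6-(hydroxymethyl)-4,6-dimethylcyclohex-3-en-1-ol | CC=1C[C@@](C)(CO)[C@H](O)CC=1 | intermediate
14 | (1R,6R)-6-hydroxy-1,3-dimethylcyclohex-3-ene-1-carbaldehyde | CC=1C[C@@](C)(C=O)[C@H](O)CC=1 | intermediate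
15 | (1R,6S)-6-[(E)-2-bromoethenyl]-4,6-dimethylcyclohex-3-en-1-ol | CC=1C[C@@](C)(/C=C/Br)[C@H](O)CC=1 | intermediate
16 | (1S,3R,4S,6R)-4-[(E)-2-bromoethenyl]-4,6-dimethyl-7-oxabicyclo[4.1.0]heptan-3-ol | C[C@@]12C[C@@](C)(/C=C/Br)[C@H](O)C[C@@H]1O2 | intermediate
17 | {[(1S,3R,4S,6R)-4-[(E)-2-bromoethenyl]-4,6-dimethyl-7-oxabicyclo[4.1.0]heptan-3-yl]oxy}(trioctyl)phosphonium bromide | C[C@@]12C[C@@](C)(/C=C/Br)[C@H](O[P+](CCCCCCCC)(CCCCCCCC)CCCCCCCC)C[C@@H]1O2.[Br-] | intermediate
18 | (1R,3S,4S,6S)-4-bromo-3-[(E)-2-bromoethenyl]-1,3-dimethyl-7-oxabicyclo[4.1.0]heptane | C[C@@]12C[C@@](C)(/C=C/Br)[C@@H](Br)C[C@@H]1O2 | intermediate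
19 | {[(1S,2S,4S,5S)-5-bromo-4-[(E)-2-bromoethenyl]-2-chloro-2,4-dimethylcyclohexyl]oxy}(triphenyl)phosphonium chloride | C[C@]1(Cl)C[C@@](C)(/C=C/Br)[C@@H](Br)C[C@@H]1O[P+](c1ccccc1)(c1ccccc1)c1ccccc1.[Cl-] | intermediate
20 | (1S,2S,4R,5S)-2-bromo-1-[(E)-2-bromoethenyl]-4,5-dichloro-1,5-dimethylcyclohexane | C[C@]1(Cl)C[C@@](C)(/C=C/Br)[C@@H](Br)C[C@H]1Cl | target

## Step count and risks

Total step count: 15. Longest linear sequence: 15 steps (fully linear from 1 and 2).

**Step 4 (desymmetrising aldol).**
- What may go wrong: the racemic C1 centre may work against the catalyst in one enantiomer of the substrate (double stereodifferentiation), which would erode the enantiotopic-group selectivity. Loss of water from the ketol or deformylation of the malonaldehyde may also compete.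
- Fallback: the stereocentre is taken out of the substrate, so that an achiral compound is desymmetrised, and the C1 methyl group is added after ring closure.
- It sets out from 1. Michael addition to but-3-en-2-one (NaOEt cat., EtOH) gives diethyl 2-methyl-2-(3-oxobutyl)propanedioate F1. LiAlH4 gives 2-(hydroxymethyl)-2-methylhexane-1,5-diol F2. Swern oxidation gives achiral 2-methyl-2-(3-oxobutyl)propanedial F3.
- (R)-Proline in DMF closes F3 to (1R,2R)-2-hydroxy-1-methyl-4-oxocyclohexane-1-carbaldehyde F4.
- The operations of steps 5 to 7 then follow. TBSOTf with 2,6-lutidine gives (1R,2R)-2-[(tert-butyldimethylsilyl)oxy]-1-methyl-4-oxocyclohexane-1-carbaldehyde F5. NaBH(OAc)3 gives (3R,4S)-3-[(tert-butyldimethylsilyl)oxy]-4-(hydroxymethyl)-4-methylcyclohexan-1-one F6. TBSCl with imidazole gives (3R,4S)-3-[(tert-butyldimethylsilyl)oxy]-4-{[(tert-butyldimethylsilyl)oxy]methyl}-4-methylcyclohexan-1-one F7.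
- Kinetic deprotonation of F7 with LDA in THF at −78 °C, expected at C1 on the side away from the silyloxy group, followed by MeI, brings the route back at 10.

**Step 14 (invertive bromination at C4).**
- What may go wrong: substitution next to the quaternary C3 is slow. E2 loss of the antiperiplanar axial C5 hydrogen or opening of the epoxide by bromide at the temperature needed may therefore overtake it.
- Fallback: activation and displacement are separated, and a far better leaving group is used so that the substitution runs near room temperature with a non-Lewis-acidic bromide source.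
- It sets out from 16. Tf2O and pyridine in CH2Cl2 at −20 °C give (1S,3R,4S,6R)-4-[(E)-2-bromoethenyl]-4,6-dimethyl-7-oxabicyclo[4.1.0]heptan-3-yl trifluoromethanesulfonate F8.
- n-Bu4NBr in toluene at rt displaces the triflate with inversion, and the route is rejoined at 18.

**Step 15 (deoxydichlorination).**
- What may go wrong: after the first chloride has opened the epoxide at C1, the second displacement at C6 is slow because C6 is flanked by the fully substituted C1. Two processes may overtake it. One is participation of the antiperiplanar C1 chlorine, which gives retention or chlorine migration and hence a trans-dichloride. The other is E2 loss of the axial C5 hydrogen.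
- Fallback: the two C–Cl bonds are made in separate operations with a different activating agent.
- It sets out from 18. Anhydrous HCl in Et2O/CH2Cl2 at −40 °C opens the epoxide at the tertiary carbon with inversion to (1S,2S,4S,5S)-5-bromo-4-[(E)-2-bromoethenyl]-2-chloro-2,4-dimethylcyclohexan-1-ol F9, which can be purified and its configuration checked.
- 1-Chloro-N,N,2-trimethylprop-1-en-1-amine in CHCl3 at 0 °C to rt then turns the C6 hydroxyl into an imidate-type leaving group. This collapses with its own chloride counter-ion in a tight ion pair with inversion, and the route is rejoined at 20.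

## Further compounds

F1 | step 4 | diethyl 2-methyl-2-(3-oxobutyl)propanedioate | CCOC(=O)C(C)(CCC(C)=O)C(=O)OCC
F2 | step 4 | 2-(hydroxymethyl)-2-methylhexane-1,5-diol | CC(O)CCC(C)(CO)CO
F3 | step 4 | 2-methyl-2-(3-oxobutyl)propanedial | CC(=O)CCC(C)(C=O)C=O
F4 | step 4 | (1R,2R)-2-hydroxy-1-methyl-4-oxocyclohexane-1-carbaldehyde | C1C[C@@](C)(C=O)[C@H](O)CC1=O
F5 | step 4 | (1R,2R)-2-[(tert-butyldimethylsilyl)oxy]-1-methyl-4-oxocyclohexane-1-carbaldehyde | C1C[C@@](C)(C=O)[C@H](O[Si](C)(C)C(C)(C)C)CC1=O
F6 | step 4 | (3R,4S)-3-[(tert-butyldimethylsilyl)oxy]-4-(hydroxymethyl)-4-methylcyclohexan-1-one | C1C[C@@](C)(CO)[C@H](O[Si](C)(C)C(C)(C)C)CC1=O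
F7 | step 4 | (3R,4S)-3-[(tert-butyldimethylsilyl)oxy]-4-{[(tert-butyldimethylsilyl)oxy]methyl}-4-methylcyclohexan-1-one | C1C[C@@](C)(CO[Si](C)(C)C(C)(C)C)[C@H](O[Si](C)(C)C(C)(C)C)CC1=O
F8 | step 14 | (1S,3R,4S,6R)-4-[(E)-2-bromoethenyl]-4,6-dimethyl-7-oxabicyclo[4.1.0]heptan-3-yl trifluoromethanesulfonate | C[C@@]12C[C@@](C)(/C=C/Br)[C@H](OS(=O)(=O)C(F)(F)F)C[C@@H]1O2
F9 | step 15 | (1S,2S,4S,5S)-5-bromo-4-[(E)-2-bromoethenyl]-2-chloro-2,4-dimethylcyclohexan-1-ol | C[C@]1(Cl)C[C@@](C)(/C=C/Br)[C@@H](Br)C[C@@H]1O
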